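The route reads the (Z)-C1'–C2'=C3'–C9' but-2-ene-1,4-dioxygenated unit of the side chain (C1' ether CH2 and C9' hydroxymethyl cis on the trisubstituted olefin) as an opened, oxidised 3-substituted furan ring. One photooxygenation converts furan 10, a 3-alkylfuran carrying the (R)-silyloxy isopropenyl terminus, into γ-hydroxybutenolide 12. The retained ring fixes the olefin geometry and delivers C1' as a lactone carbonyl and C9' as a lactol, so the two termini differ in oxidation level. Afterwards C9' is reduced and silylated, C1' is reduced and etherified with 4-hydroxy-5-methylcoumarin, and C6' is inverted to the (S)-hydroperoxide by sulfonate displacement.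

Key step: step 7

Assumption: side-chain locants run C1' (ether CH2), C2'=C3', C6' (peroxy carbon), with C9' the hydroxymethyl carbon on C3'; in the CBS step the α-branched isopropenyl group is taken to act as the larger ketone substituent, as is usual for 2-substituted enones.

Step 1
Reactants: 1 3-furaldehyde; 2 triethyl phosphonoacetate
Product: 3 ethyl (2E)-3-(furan-3-yl)prop-2-enoate
Conditions: NaH, THF, 0 °C → rt
Reagents that add atoms: none
Why: Horner–Wadsworth–Emmons olefination of a non-enolisable aromatic aldehyde with the stabilised phosphonate anion should give the E-acrylate, whose geometry is erased in step 2.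

Step 2
Reactants: 3 ethyl (2E)-3-(furan-3-yl)prop-2-enoate
Product: 4 ethyl 3-(furan-3-yl)propanoate
Conditions: NaBH4, NiCl2·6H2O (cat.), EtOH, 0 °C
Reagents that add atoms: none
Why: Nickel boride conjugate reduction should saturate the electron-poor acrylate C=C while leaving the ester and the furan ring, which hydrogenation over Pd could attack, untouched.

Step 3
Reactants: 4 ethyl 3-(furan-3-yl)propanoate
Product: 5 3-(furan-3-yl)-N-methoxy-N-methylpropanamide
Conditions: MeNHOMe·HCl, i-PrMgCl, THF, −20 °C
Reagents that add atoms: N,O-dimethylhydroxylamine hydrochloride, CNOC.Cl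
Why: Aminolysis of the unhindered ester by the chloromagnesium amide (Weinreb amide synthesis) is fast at low temperature and should stop cleanly at the amide.

Step 4
Reactants: 5 3-(furan-3-yl)-N-methoxy-N-methylpropanamide; 6 2-bromopropene
Product: 8 5-(furan-3-yl)-2-methylpent-1-en-3-one, via isopropenylmagnesium bromide 7 (not isolated)
Conditions: 6, Mg, THF, rt; then 5, 0 °C; inverse quench into cold aq. NH4Cl
Reagents that add atoms: none
Why: In this Weinreb ketone synthesis the chelated tetrahedral adduct of Grignard 7 survives until the quench, so neither a second addition nor conjugate addition to the enone should occur, and the cold acidic quench keeps the released amine from adding to the enone.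

Step 5
Reactants: 8 5-(furan-3-yl)-2-methylpent-1-en-3-one
Product: 9 (3R)-5-(furan-3-yl)-2-methylpent-1-en-3-ol
Conditions: (S)-Me-CBS (0.2 equiv), BH3·SMe2, THF, −30 °C; MeOH quench
Reagents that add atoms: none
Why: In the Corey–Bakshi–Shibata reduction the ketone binds the (S)-oxazaborolidine–borane complex with the isopropenyl group as the large substituent, so hydride should reach the face that gives the (R)-carbinol (the sense of acetophenone to (R)-1-phenylethanol) faster than borane hydroborates the alkene.

Step 6
Reactants: 9 (3R)-5-(furan-3-yl)-2-methylpent-1-en-3-ol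
Product: 10 3-[(3R)-4-methyl-3-(triethylsilyloxy)pent-4-enyl]furan
Conditions: TESCl, imidazole, DMAP (cat.), CH2Cl2, 0 °C
Reagents that add atoms: chlorotriethylsilane, CC[Si](Cl)(CC)CC
Why: Standard silylation of a secondary allylic alcohol leaves the C–O bond and thus the C6' configuration untouched and installs a group that can later be removed under very mild acid.

Step 7
Reactants: 10 3-[(3R)-4-methyl-3-(triethylsilyloxy)pent-4-enyl]furan
Product: 12 5-hydroxy-4-[(3R)-4-methyl-3-(triethylsilyloxy)pent-4-enyl]furan-2(5H)-one (lactol epimers), via furan endoperoxide 11 (not isolated)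
Conditions: O2, hν (visible), rose bengal (polymer-bound, cat.), i-Pr2NEt (5 equiv), CH2Cl2, −78 °C; then rt, pH 5 phosphate wash
Reagents that add atoms: dioxygen (reacting as singlet oxygen), O=O
Why: Sensitised singlet oxygen should add suprafacially in a [4+2] sense across C2 and C5 of the electron-rich furan to give bicyclic endoperoxide 11, which is stable enough at −78 °C for the amine to remove the bridgehead hydrogen on the unsubstituted side (furan C5, future C1') in a Kornblum–DeLaMare fragmentation; this breaks the O–O bond, makes that carbon the lactone carbonyl and leaves the second peroxide oxygen as the lactol OH on furan C2 (future C9'). The closest known reaction type is the base-mediated photooxygenation of 3-alkylfurans to β-substituted γ-hydroxybutenolides. No ring is closed in the product: the transient peroxide bridge is opened again and the original five-membered oxygen heterocycle survives as the butenolide, which holds C1' and C9' cis across C2'=C3'. The only new stereocentre is the lactol carbon, formed without control as an equilibrating epimer mixture that does not matter because step 8 removes it; C6' is not involved. Two selectivities are needed: regioselective deprotonation, secured by the C3 side chain, which screens the neighbouring bridgehead hydrogen from the bulky amine, and chemoselectivity for the furan over the isopropenyl group, secured by the far higher rate of singlet oxygen with a furan diene than with an unactivated 1,1-disubstituted alkene, irradiation being stopped once 10 is consumed.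

Step 8
Reactants: 12 5-hydroxy-4-[(3R)-4-methyl-3-(triethylsilyloxy)pent-4-enyl]furan-2(5H)-one
Product: 14 4-[(3R)-4-methyl-3-(triethylsilyloxy)pent-4-enyl]furan-2(5H)-one, via ring-opened hydroxy acid 13 (not isolated)
Conditions: NaBH4, EtOH, 0 °C; then aq. citric acid (pH 4), rt
Reagents that add atoms: none
Why: Under basic borohydride the lactol reacts as its ring-opened formyl carboxylate, so only the C9' aldehyde is reduced and the cis hydroxy acid 13 should relactonise on mild acidification to the butenolide, the pH being kept high enough to spare the silyl ether.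

Step 9
Reactants: 14 4-[(3R)-4-methyl-3-(triethylsilyloxy)pent-4-enyl]furan-2(5H)-one
Product: 15 (2Z,6R)-3-(hydroxymethyl)-N-methoxy-N,7-dimethyl-6-(triethylsilyloxy)octa-2,7-dienamide
Conditions: MeNHOMe·HCl, AlMe3, CH2Cl2, 0 °C → rt; Rochelle salt; crude product used directly
Reagents that add atoms: N,O-dimethylhydroxylamine hydrochloride, CNOC.Cl
Why: Aluminium-amide aminolysis of the lactone (Weinreb amidation) should open the ring at the C1' carbonyl with the Z geometry inherited from the ring, conjugate addition being disfavoured at the β,β-disubstituted carbon, and the product is not chromatographed because it can relactonise.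

Step 10
Reactants: 15 (2Z,6R)-3-(hydroxymethyl)-N-methoxy-N,7-dimethyl-6-(triethylsilyloxy)octa-2,7-dienamide
Product: 16 (2Z,6R)-3-[(tert-butyldiphenylsilyloxy)methyl]-N-methoxy-N,7-dimethyl-6-(triethylsilyloxy)octa-2,7-dienamide
Conditions: TBDPSCl, imidazole, DMF, 0 °C → rt
Reagents that add atoms: tert-butyl(chloro)diphenylsilane, CC(C)(C)[Si](Cl)(c1ccccc1)c1ccccc1
Why: Silylation of the primary allylic C9' hydroxyl blocks relactonisation and uses a silyl group far more acid-stable than triethylsilyl, so the two silyl ethers can be removed independently later.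

Step 11
Reactants: 16 (2Z,6R)-3-[(tert-butyldiphenylsilyloxy)methyl]-N-methoxy-N,7-dimethyl-6-(triethylsilyloxy)octa-2,7-dienamide
Product: 18 (2Z,6R)-3-[(tert-butyldiphenylsilyloxy)methyl]-7-methyl-6-(triethylsilyloxy)octa-2,7-dien-1-ol, via Z-enal 17 (not isolated)
Conditions: DIBAL-H, THF, −78 °C; then MeOH, CeCl3·7H2O, NaBH4, −78 → 0 °C; Rochelle salt
Reagents that add atoms: none
Why: DIBAL reduction of the Weinreb amide stops at the chelated hemiaminal, and the aldehyde released on methanol quench should be reduced at once under Luche conditions (1,2-selective), so the isomerisation-prone Z-enal never accumulates.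

Step 12
Reactants: 19 2'-hydroxy-6'-methylacetophenone
Product: 20 4-hydroxy-5-methylcoumarin
Conditions: NaH, (EtO)2CO, toluene, 110 °C; aq. HCl
Reagents that add atoms: diethyl carbonate, CCOC(=O)OCC
Why: Claisen-type acylation of the ketone enolate by the carbonate followed by lactonisation onto the phenoxide is the standard route from 2-hydroxyacetophenones to 4-hydroxycoumarins.

Step 13
Reactants: 18 (2Z,6R)-3-[(tert-butyldiphenylsilyloxy)methyl]-7-methyl-6-(triethylsilyloxy)octa-2,7-dien-1-ol; 20 4-hydroxy-5-methylcoumarin
Product: 21 4-{[(2Z,6R)-3-[(tert-butyldiphenylsilyloxy)methyl]-7-methyl-6-(triethylsilyloxy)octa-2,7-dien-1-yl]oxy}-5-methyl-2H-chromen-2-one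
Conditions: PPh3, DIAD, THF, 0 °C → rt
Reagents that add atoms: none
Why: In this Mitsunobu etherification the acidic 4-hydroxycoumarin (pKa about 4) protonates the betaine and its O4 should displace the oxyphosphonium of the unhindered primary allylic alcohol by SN2 at C1', under neutral conditions that allow neither silyl migration nor olefin isomerisation.

Step 14
Reactants: 21 4-{[(2Z,6R)-3-[(tert-butyldiphenylsilyloxy)methyl]-7-methyl-6-(triethylsilyloxy)octa-2,7-dien-1-yl]oxy}-5-methyl-2H-chromen-2-one
Product: 22 4-{[(2Z,6R)-3-[(tert-butyldiphenylsilyloxy)methyl]-6-hydroxy-7-methylocta-2,7-dien-1-yl]oxy}-5-methyl-2H-chromen-2-one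
Conditions: PPTS (cat.), MeOH/CH2Cl2, 0 °C → rt
Reagents that add atoms: none
Why: Acid-catalysed methanolysis cleaves the triethylsilyl ether orders of magnitude faster than the tert-butyldiphenylsilyl ether, and the weak acid should not ionise the allylic aryl ether.

Step 15
Reactants: 22 4-{[(2Z,6R)-3-[(tert-butyldiphenylsilyloxy)methyl]-6-hydroxy-7-methylocta-2,7-dien-1-yl]oxy}-5-methyl-2H-chromen-2-one
Product: 24 4-{[(2Z,6S)-3-[(tert-butyldiphenylsilyloxy)methyl]-6-hydroperoxy-7-methylocta-2,7-dien-1-yl]oxy}-5-methyl-2H-chromen-2-one, via allylic mesylate 23 (not isolated)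
Conditions: MsCl, Et3N, CH2Cl2, −40 °C; then H2O2 (anhydrous, Et2O, large excess), −40 → 0 °C
Reagents that add atoms: hydrogen peroxide, OO
Why: Mesylation retains configuration, and SN2 displacement of the sulfonate by hydrogen peroxide, an α-effect oxygen nucleophile used in large excess at low temperature in a weakly ionising medium, should invert C6' from R to S; the mesylate is used in the flask because secondary allylic sulfonates ionise on standing.

Step 16
Reactants: 24 4-{[(2Z,6S)-3-[(tert-butyldiphenylsilyloxy)methyl]-6-hydroperoxy-7-methylocta-2,7-dien-1-yl]oxy}-5-methyl-2H-chromen-2-one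
Product: 25 4-{[(2Z,6S)-6-hydroperoxy-3-(hydroxymethyl)-7-methylocta-2,7-dien-1-yl]oxy}-5-methyl-2H-chromen-2-one (CNP0171309.1)
Conditions: HF·pyridine, pyridine, THF, 0 °C → rt
Reagents that add atoms: none
Why: Buffered fluoride cleavage of the primary silyl ether is neither basic enough to dehydrate the secondary hydroperoxide to the enone nor acidic enough to ionise the allylic aryl ether, so the hydroperoxide and the coumarin should survive.

Compound list
1 | 3-furaldehyde | O=Cc1ccoc1 | starting material
2 | triethyl phosphonoacetate | CCOC(=O)CP(=O)(OCC)OCC | starting material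
3 | ethyl (2E)-3-(furan-3-yl)prop-2-enoate | CCOC(=O)/C=C/c1ccoc1 | intermediate
4 | ethyl 3-(furan-3-yl)propanoate | CCOC(=O)CCc1ccoc1 | intermediate
5 | 3-(furan-3-yl)-N-methoxy-N-methylpropanamide | CON(C)C(=O)CCc1ccoc1 | intermediate
6 | 2-bromopropene | C=C(C)Br | starting material
7 | isopropenylmagnesium bromide | C=C(C)[Mg]Br | intermediate (not isolated)
8 | 5-(furan-3-yl)-2-methylpent-1-en-3-one | C=C(C)C(=O)CCc1ccoc1 | intermediate
9 | (3R)-5-(furan-3-yl)-2-methylpent-1-en-3-ol | C=C(C)[C@@H](CCc1ccoc1)O | intermediate
10 | 3-[(3R)-4-methyl-3-(triethylsilyloxy)pent-4-enyl]furan | C=C(C)[C@@H](CCc1ccoc1)O[Si](CC)(CC)CC | intermediate (key-step precursor)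
11 | 5-[(3R)-4-methyl-3-(triethylsilyloxy)pent-4-enyl]-2,3,7-trioxabicyclo[2.2.1]hept-5-ene (bridgehead epimers) | C=C(C)[C@@H](CCC1=CC2OOC1O2)O[Si](CC)(CC)CC | intermediate (not isolated)
12 | 5-hydroxy-4-[(3R)-4-methyl-3-(triethylsilyloxy)pent-4-enyl]furan-2(5H)-one (lactol epimers) | C=C(C)[C@@H](CCC1=CC(=O)OC1O)O[Si](CC)(CC)CC | intermediate (key-step product)
13 | (2Z,6R)-3-(hydroxymethyl)-7-methyl-6-(triethylsilyloxy)octa-2,7-dienoic acid (sodium salt in the flask) | C=C(C)[C@@H](CC/C(CO)=C/C(=O)O)O[Si](CC)(CC)CC | intermediate (not isolated)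
14 | 4-[(3R)-4-methyl-3-(triethylsilyloxy)pent-4-enyl]furan-2(5H)-one | C=C(C)[C@@H](CCC1=CC(=O)OC1)O[Si](CC)(CC)CC | intermediate
15 | (2Z,6R)-3-(hydroxymethyl)-N-methoxy-N,7-dimethyl-6-(triethylsilyloxy)octa-2,7-dienamide | C=C(C)[C@@H](CC/C(CO)=C/C(=O)N(C)OC)O[Si](CC)(CC)CC | intermediate
16 | (2Z,6R)-3-[(tert-butyldiphenylsilyloxy)methyl]-N-methoxy-N,7-dimethyl-6-(triethylsilyloxy)octa-2,7-dienamide | C=C(C)[C@@H](CC/C(CO[Si](c1ccccc1)(c1ccccc1)C(C)(C)C)=C/C(=O)N(C)OC)O[Si](CC)(CC)CC | intermediate
17 | (2Z,6R)-3-[(tert-butyldiphenylsilyloxy)methyl]-7-methyl-6-(triethylsilyloxy)octa-2,7-dienal | C=C(C)[C@@H](CC/C(CO[Si](c1ccccc1)(c1ccccc1)C(C)(C)C)=C/C=O)O[Si](CC)(CC)CC | intermediate (not isolated)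
18 | (2Z,6R)-3-[(tert-butyldiphenylsilyloxy)methyl]-7-methyl-6-(triethylsilyloxy)octa-2,7-dien-1-ol | C=C(C)[C@@H](CC/C(CO[Si](c1ccccc1)(c1ccccc1)C(C)(C)C)=C/CO)O[Si](CC)(CC)CC | intermediate
19 | 2'-hydroxy-6'-methylacetophenone | CC(=O)c1c(C)cccc1O | starting material
20 | 4-hydroxy-5-methylcoumarin | Cc1cccc2oc(=O)cc(O)c12 | intermediate
21 | 4-{[(2Z,6R)-3-[(tert-butyldiphenylsilyloxy)methyl]-7-methyl-6-(triethylsilyloxy)octa-2,7-dien-1-yl]oxy}-5-methyl-2H-chromen-2-one | C=C(C)[C@@H](CC/C(CO[Si](c1ccccc1)(c1ccccc1)C(C)(C)C)=C/COc1cc(=O)oc2cccc(C)c12)O[Si](CC)(CC)CC | intermediate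
22 | 4-{[(2Z,6R)-3-[(tert-butyldiphenylsilyloxy)methyl]-6-hydroxy-7-methylocta-2,7-dien-1-yl]oxy}-5-methyl-2H-chromen-2-one | C=C(C)[C@@H](CC/C(CO[Si](c1ccccc1)(c1ccccc1)C(C)(C)C)=C/COc1cc(=O)oc2cccc(C)c12)O | intermediate
23 | (2Z,6R)-3-[(tert-butyldiphenylsilyloxy)methyl]-7-methyl-1-[(5-methyl-2-oxo-2H-chromen-4-yl)oxy]octa-2,7-dien-6-yl methanesulfonate | C=C(C)[C@@H](CC/C(CO[Si](c1ccccc1)(c1ccccc1)C(C)(C)C)=C/COc1cc(=O)oc2cccc(C)c12)OS(C)(=O)=O | intermediate (not isolated)
24 | 4-{[(2Z,6S)-3-[(tert-butyldiphenylsilyloxy)methyl]-6-hydroperoxy-7-methylocta-2,7-dien-1-yl]oxy}-5-methyl-2H-chromen-2-one | C=C(C)[C@H](CC/C(CO[Si](c1ccccc1)(c1ccccc1)C(C)(C)C)=C/COc1cc(=O)oc2cccc(C)c12)OO | intermediate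
25 | 4-{[(2Z,6S)-6-hydroperoxy-3-(hydroxymethyl)-7-methylocta-2,7-dien-1-yl]oxy}-5-methyl-2H-chromen-2-one (CNP0171309.1) | C=C(C)[C@H](CC/C(=C/COc1cc(=O)oc2cccc(C)c12)CO)OO | target

Total step count: 16. Longest linear sequence: 15 steps (steps 1–11 and 13–16); step 12 is a one-step side branch.

Steps most likely to fail

Step 15. The allylic mesylate may ionise before it is displaced, which would erode the configuration at C6', deliver the peroxide to the terminal methylene with allylic transposition, or end in elimination. The fallback sets out from 22 and uses a protected, anionic peroxide nucleophile. Mesylate 23 would be made as before, freed of amine salts cold and treated at once with 2-methoxypropan-2-yl hydroperoxide and CsOH·H2O in DMF at 0 °C. This much stronger nucleophile in a dipolar aprotic medium should enforce bimolecular inversion and give the peroxyketal 4-{[(2Z,6S)-3-[(tert-butyldiphenylsilyloxy)methyl]-6-[(2-methoxypropan-2-yl)peroxy]-7-methylocta-2,7-dien-1-yl]oxy}-5-methyl-2H-chromen-2-one F1, which is stable to chromatography. AcOH/THF/H2O at rt would then release the hydroperoxide, and the route is rejoined at 24.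

Step 7. The endoperoxide may fragment from the wrong bridgehead, decay by solvolysis or over-oxidation before the amine acts, or the side-chain alkene may undergo an ene reaction on long irradiation. The fallback sets out from 10 and fixes the oxidation site by C–H borylation. Iridium-catalysed borylation ([Ir(OMe)(cod)]2, dtbpy, B2pin2, THF, rt) is sterically controlled and should functionalise the furan α-position remote from the side chain, giving 4,4,5,5-tetramethyl-2-{4-[(3R)-4-methyl-3-(triethylsilyloxy)pent-4-enyl]furan-2-yl}-1,3,2-dioxaborolane F2. Oxidation of the C–B bond (NaBO3·4H2O, THF/H2O, rt) would give the 2-hydroxyfuran, which tautomerises (Et3N if needed) to the conjugated butenolide. The route is rejoined at 14, bypassing 12 and step 8.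

Step 13. The ambident coumarin may be alkylated at the lactone carbonyl oxygen or at C3, the allylic oxyphosphonium may be captured in an SN2′ sense, or the peri methyl group may slow the coupling. The fallback sets out from 18 and replaces the redox condensation by a direct alkylation. CBr4, PPh3 and 2,6-lutidine in CH2Cl2 at −20 °C would give (2Z,6R)-1-bromo-3-[(tert-butyldiphenylsilyloxy)methyl]-7-methyl-6-(triethylsilyloxy)octa-2,7-diene F3. Treating 20 with F3 and K2CO3 in acetone at rt, the usual conditions for O4-allylation of 4-hydroxycoumarins, rejoins the route at 21.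

Further compounds
F1 | step 15 | 4-{[(2Z,6S)-3-[(tert-butyldiphenylsilyloxy)methyl]-6-[(2-methoxypropan-2-yl)peroxy]-7-methylocta-2,7-dien-1-yl]oxy}-5-methyl-2H-chromen-2-one | C=C(C)[C@H](CC/C(CO[Si](c1ccccc1)(c1ccccc1)C(C)(C)C)=C/COc1cc(=O)oc2cccc(C)c12)OOC(C)(C)OC
F2 | step 7 | 4,4,5,5-tetramethyl-2-{4-[(3R)-4-methyl-3-(triethylsilyloxy)pent-4-enyl]furan-2-yl}-1,3,2-dioxaborolane | C=C(C)[C@@H](CCc1coc(B2OC(C)(C)C(C)(C)O2)c1)O[Si](CC)(CC)CC
F3 | step 13 | (2Z,6R)-1-bromo-3-[(tert-butyldiphenylsilyloxy)methyl]-7-methyl-6-(triethylsilyloxy)octa-2,7-diene | C=C(C)[C@@H](CC/C(CO[Si](c1ccccc1)(c1ccccc1)C(C)(C)C)=C/CBr)O[Si](CC)(CC)CC
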